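Ring B (labdane numbering) is treated as a [3+3] union. C6, the acetoxy carbon, lies between C5 and C7, so a C6 ketone makes both flanking carbons nucleophilic; C8=C9–C10 is read as an acetylacetone-derived enone, electrophilic at C10 and at the C8 carbonyl. An acyclic enedione, held together only by the C1–C4 tether, is closed by a chiral-acid-catalysed intramolecular Michael addition/aldol condensation that makes C5–C10 (ring A, quaternary C10) and C7–C8 (ring B) in one operation. The Δ7-6-ketone formed is transposed to the Δ8-6β-ol through its dienol acetate and acetylated. The precursor comes from Negishi union of a mesityl oxide-derived alkylzinc with a butenolide-bearing enol triflate.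

Key step: step 7

Remark on numbering: ring A is C1–C5 and C10; ring B is C5–C10; C11–C12 is the linker; the butenolide is C13–C16; C8 and C10 each carry a methyl and C4 carries two.
Assumption: the antipode of the chiral acid that gives the drawn enantiomer in step 7 cannot be predicted and would be fixed by a catalyst screen. 4-Bromofuran-2(5H)-one is taken as commercial. Alkenes 6 and 12 are drawn as the Z isomers, but their geometry does not matter for the route.

Step 1
Reactants: 1 4-bromofuran-2(5H)-one; 2 tributyl(vinyl)stannane
Product: 3 4-vinylfuran-2(5H)-one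
Conditions: Pd2(dba)3 (2.5 mol%), AsPh3 (10 mol%), BHT (cat.), THF, 50 °C; used at once
Reagents that add atoms: none
Why: Stille coupling at the vinylogous acyl bromide runs under neutral, nucleophile-free conditions and transfers the vinyl group without touching the lactone; no stereocentre is formed.

Step 2
Reactants: 3 4-vinylfuran-2(5H)-one; 4 pentane-2,4-dione
Product: 5 3-[2-(5-oxo-2,5-dihydrofuran-3-yl)ethyl]pentane-2,4-dione
Conditions: K2CO3 (20 mol%), MeCN, 0 °C → rt, the vinylbutenolide added slowly to the diketone
Reagents that add atoms: none
Why: In this vinylogous (1,6-) Michael addition the soft diketone enolate attacks the unsubstituted terminal vinyl carbon of the dienoate (1,4-attack is blocked at the fully substituted ring β-carbon), reprotonation restores the conjugated butenolide, and slow addition of the diene keeps the less acidic, more hindered mono-adduct from adding a second time; no stereocentre is formed.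

Step 3
Reactants: 5 3-[2-(5-oxo-2,5-dihydrofuran-3-yl)ethyl]pentane-2,4-dione
Product: 6 (Z)-4-oxo-3-[2-(5-oxo-2,5-dihydrofuran-3-yl)ethyl]pent-2-en-2-yl triflate
Conditions: LiOTf, Et3N, Tf2O, CH2Cl2, −78 → 0 °C
Reagents that add atoms: trifluoromethanesulfonic anhydride, O=S(=O)(OS(=O)(=O)C(F)(F)F)C(F)(F)F
Why: O-Triflation of the lithium-chelated diketone enolate should give the β-triflyloxy enone (a vinylogous acyl triflate), expected mainly as the Z isomer.

Step 4
Reactants: 7 mesityl oxide; 8 allyltrimethylsilane
Product: 9 4,4-dimethylhept-6-en-2-one
Conditions: TiCl4, CH2Cl2, −78 °C; then H2O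
Reagents that add atoms: none
Why: Hosomi–Sakurai conjugate allylation of the TiCl4-activated β,β-disubstituted enone creates the quaternary C4 with its two methyls and leaves the C5–C6(=O)–C7 methyl ketone.

Step 5
Reactants: 9 4,4-dimethylhept-6-en-2-one
Product: 10 7-bromo-4,4-dimethylheptan-2-one
Conditions: HBr (g), dibenzoyl peroxide (cat.), pentane, 0 °C
Reagents that add atoms: hydrogen bromide, Br
Why: Peroxide-initiated radical-chain (Kharasch) hydrobromination places bromine on the terminal carbon, and the ketone should be inert to the bromine-atom chain at 0 °C.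

Step 6
Reactants: 10 7-bromo-4,4-dimethylheptan-2-one; 6 (Z)-enol triflate
Product: 12 4-[(3Z)-3-acetyl-4,8,8-trimethyl-10-oxoundec-3-en-1-yl]furan-2(5H)-one (acyclic enedione precursor), via alkylzinc bromide 11 (not isolated)
Conditions: Zn dust, LiCl, THF, 50 °C; then the enol triflate, Pd(dppf)Cl2 (3 mol%), THF, rt → 40 °C
Reagents that add atoms: none
Why: LiCl-assisted zinc insertion gives a ketone-tolerant primary alkylzinc, and Negishi coupling at the activated C–OTf bond forms C1–C10 with retention of alkene geometry while the butenolide and both ketones stay inert to the organozinc.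

Step 7
Reactants: 12 acyclic enedione precursor
Product: 15 6-oxolabda-7,13-dien-15,16-olide (5α-H 9α-H 10β-Me), via Michael adduct 13 (not isolated), via ketol 14 (not isolated)
Conditions: BINOL-derived N-triflylphosphoramide or confined imidodiphosphorimidate (10 mol%, its enantiomer chosen to give 15), toluene, 60 °C under reduced-pressure reflux, condensate returned through 5 Å MS
Reagents that add atoms: none
Why: Proposed new method: the strong chiral acid O-protonates the tetrasubstituted enone to a hydroxyallyl cation with tertiary-cation character at C10, which is captured inside the chiral ion pair by the C5=C6 enol of the methyl ketone (13); acid-catalysed aldol addition of the C6=C7 enol to the C8 ketone (14) and dehydration then give the conjugated enone, the closest known reaction types being chiral-phosphoric-acid-catalysed Robinson-type annulations and chiral-acid-catalysed asymmetric Nazarov and cation–olefin cyclisations of protonated enones. Ring A closes 6-(enolexo)-exo-trig and ring B 6-(enolendo)-exo-trig. C10 is set by the counter-anion, which shields one face of the planar cationic C10 (alkene geometry is lost on protonation, so the Z/E ratio of 12 is irrelevant); C5 is epimerisable α to the C6 ketone and should settle thermodynamically trans (5α-H) to the 10β-methyl; C9 is not controlled and is erased in step 8. The Michael step needs no regiocontrol, since only C5 reaches C10 through a six-membered transition state (C7 would give an eight-membered ring). The aldol step needs C7→C8 closure over the alternative C8-methyl→C6 closure, which is secured because the C6 carbonyl is buried between quaternary C4 and C10 and because the alternative enone would press its vinylic methyl against the C4 methyls.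

Step 8
Reactants: 15 6-oxolabda-7,13-dien-15,16-olide
Product: 16 6-acetoxylabda-6,8,13-trien-15,16-olide
Conditions: isopropenyl acetate, p-TsOH·H2O (5 mol%), 95 °C (acetone distilled off)
Reagents that add atoms: isopropenyl acetate, CC(=C)OC(C)=O
Why: Acid-catalysed thermodynamic enol acetylation proceeds by γ-enolisation at C9–H to the linear 6-acetoxy-6,8-diene (the cross-conjugated Δ5 isomer is disfavoured by strain against the C4 methyls), which erases C9 and places the ring alkene at C8=C9.

Step 9
Reactants: 16 6-acetoxylabda-6,8,13-trien-15,16-olide
Product: 18 6β-hydroxylabda-8,13-dien-15,16-olide, via deconjugated ketone 17 (not isolated)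
Conditions: NaBH4, EtOH–THF–H2O, 0 °C → rt
Reagents that add atoms: none
Why: This is the classical deconjugative borohydride reduction of a dienol acetate (the Δ4-3-ketosteroid to Δ5-3-ol protocol): acetyl cleavage gives the dienolate, kinetic protonation at C7 gives β,γ-enone 17, and 17 is reduced faster than it reconjugates, with hydride entering C6 from the α-face because the β-face is screened by the syn-axial 4β- and 10β-methyls, so the axial 6β-alcohol (6R) should result.

Step 10
Reactants: 18 6β-hydroxylabda-8,13-dien-15,16-olide
Product: 19 6β-acetoxylabda-8,13-dien-15,16-olide (target; 5S,6R,10S)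
Conditions: Ac2O, DMAP, pyridine, 40 °C
Reagents that add atoms: acetic anhydride, CC(=O)OC(C)=O
Why: DMAP-catalysed acyl transfer esterifies the hindered axial secondary alcohol without changing the C6 configuration or opening the butenolide.

Compound list
1 | 4-bromofuran-2(5H)-one | O=C1C=C(Br)CO1 | starting material
2 | tributyl(vinyl)stannane | C=C[Sn](CCCC)(CCCC)CCCC | starting material
3 | 4-vinylfuran-2(5H)-one | C=CC1=CC(=O)OC1 | intermediate
4 | pentane-2,4-dione | CC(=O)CC(C)=O | starting material
5 | 3-[2-(5-oxo-2,5-dihydrofuran-3-yl)ethyl]pentane-2,4-dione | CC(=O)C(CCC1=CC(=O)OC1)C(C)=O | intermediate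
6 | (Z)-4-oxo-3-[2-(5-oxo-2,5-dihydrofuran-3-yl)ethyl]pent-2-en-2-yl trifluoromethanesulfonate | C/C(OS(=O)(=O)C(F)(F)F)=C(\CCC1=CC(=O)OC1)C(C)=O | intermediate
7 | mesityl oxide (4-methylpent-3-en-2-one) | CC(C)=CC(C)=O | starting material
8 | allyltrimethylsilane | C=CC[Si](C)(C)C | starting material
9 | 4,4-dimethylhept-6-en-2-one | CC(=O)CC(C)(C)CC=C | intermediate
10 | 7-bromo-4,4-dimethylheptan-2-one | CC(=O)CC(C)(C)CCCBr | intermediate
11 | (4,4-dimethyl-6-oxoheptyl)zinc bromide | CC(=O)CC(C)(C)CCC[Zn]Br | intermediate (not isolated)
12 | 4-[(3Z)-3-acetyl-4,8,8-trimethyl-10-oxoundec-3-en-1-yl]furan-2(5H)-one | CC(=O)CC(C)(C)CCC/C(C)=C(/CCC1=CC(=O)OC1)C(C)=O | intermediate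
13 | Michael adduct: monocyclic 1,5-diketone with the C5–C10 bond formed (5α-H, 10β-methyl; C9 epimers) | CC(=O)[C@H]1C(C)(C)CCC[C@]1(C)C(CCC2=CC(=O)OC2)C(C)=O | intermediate (not isolated)
14 | ketol: 8-hydroxy-6-oxolabd-13-en-15,16-olide (C8/C9 epimers) | O=C1CC(C)(O)C(CCC2=CC(=O)OC2)[C@@]2(C)CCCC(C)(C)[C@H]12 | intermediate (not isolated)
15 | 6-oxolabda-7,13-dien-15,16-olide (5α-H, 9α-H, 10β-methyl) | O=C1C=C(C)[C@H](CCC2=CC(=O)OC2)[C@@]2(C)CCCC(C)(C)[C@H]12 | intermediate
16 | 6-acetoxylabda-6,8,13-trien-15,16-olide | CC(=O)OC1=CC(C)=C(CCC2=CC(=O)OC2)[C@@]2(C)CCCC(C)(C)[C@H]12 | intermediate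
17 | 6-oxolabda-8,13-dien-15,16-olide | O=C1CC(C)=C(CCC2=CC(=O)OC2)[C@@]2(C)CCCC(C)(C)[C@H]12 | intermediate (not isolated)
18 | 6β-hydroxylabda-8,13-dien-15,16-olide | O[C@@H]1CC(C)=C(CCC2=CC(=O)OC2)[C@@]2(C)CCCC(C)(C)[C@H]12 | intermediate
19 | 6β-acetoxylabda-8,13-dien-15,16-olide, (5S,6R,10S) | CC(=O)O[C@@H]1CC(C)=C(CCC2=CC(=O)OC2)[C@@]2(C)CCCC(C)(C)[C@H]12 | target

Total steps: 10. Longest linear sequence: 8 (steps 1, 2, 3, 6, 7, 8, 9, 10).

Steps most likely to fail

Step 7 (labelled step). The enol may fail to add to the hindered, weakly electrophilic tetrasubstituted enone under a catalytic chiral acid, or the ion pair may discriminate the two faces of C10 poorly. The fallback uses known chemistry and sets out from 12. It is cyclised with an achiral strong acid (TsOH·H2O, toluene, reflux, Dean–Stark), the classical acid-mediated Michael/aldol annulation, to the racemic enone. The enantiomers are then separated by preparative chromatography on a chiral stationary phase. This returns to the route at 15 and leaves the enantiomer ent-6-oxolabda-7,13-dien-15,16-olide F1, which is set aside.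

Step 9. Borohydride may reduce the butenolide (conjugate or lactone reduction) during the long exposure, or the dienolate may reprotonate at C9 and reconjugate before reduction, leading to the allylic Δ7-alcohol. The fallback sets out from 16 and separates unmasking from reduction. The enol acetate is cleaved without hydride (K2CO3 cat., MeOH, −20 °C, quenched into pH 7 buffer) so that kinetic C7-protonation gives 17, which is now isolated. 17 is then reduced under Luche conditions (NaBH4, CeCl3·7H2O, MeOH, −78 °C), which are selective for 1,2-reduction of the ketone over the unsaturated lactone. This returns at 18 (no new compound, F0).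

Step 2. The isolated vinylbutenolide may polymerise or dimerise by Diels–Alder reaction before the diketone adds, and the adduct may add a second time. The fallback sets out from 1 and avoids free 3. Suzuki–Miyaura coupling of 1 with potassium (2-benzyloxyethyl)trifluoroborate (Pd cat., Cs2CO3, toluene–H2O) gives 4-[2-(benzyloxy)ethyl]furan-2(5H)-one F2. Debenzylation with BCl3 (CH2Cl2, −78 °C) gives 4-(2-hydroxyethyl)furan-2(5H)-one F3. Appel iodination (I2, PPh3, imidazole) gives 4-(2-iodoethyl)furan-2(5H)-one F4. Alkylation of 4 with F4 (K2CO3, acetone) then proceeds by direct substitution or by slow in-situ elimination/1,6-addition, which keeps the concentration of the diene low, and returns at 5.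

Further compounds
F1 | step 7 | ent-6-oxolabda-7,13-dien-15,16-olide (enantiomer of 15) | O=C1C=C(C)[C@@H](CCC2=CC(=O)OC2)[C@]2(C)CCCC(C)(C)[C@@H]12
F0 | step 9 | none | none
F2 | step 2 | 4-[2-(benzyloxy)ethyl]furan-2(5H)-one | O=C1C=C(CCOCc2ccccc2)CO1
F3 | step 2 | 4-(2-hydroxyethyl)furan-2(5H)-one | O=C1C=C(CCO)CO1
F4 | step 2 | 4-(2-iodoethyl)furan-2(5H)-one | O=C1C=C(CCI)CO1
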